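The C7–C8–C9 stereotriad of the seven-membered ring (numbered C5 spiro carbon, C6 CH2, C7 and C8 CHMe, C9 carbinol) is mapped onto a trans-3,4-disubstituted γ-butyrolactone whose carbonyl and acetal carbons end as the two methyl groups. In one operation a lithiated ring-B aryl dithiane adds to the (5R)-menthyloxybutenolide and the resulting enolate is trapped by 3,4,5-trimethoxybenzaldehyde (ring A), forming the C6–C7 and C8–C9 bonds and all three stereocentres. The precursors are the butenolide, a silyl-protected syringaldehyde dithiane and the aldehyde; a late phenol oxidation closes the spiro ring by joining ring A to C5.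

Key step: step 5

Remarks on the chemistry:
- Lactone atoms are numbered O1, C2 (carbonyl), C3, C4, C5 (acetal).
- The ring-B phenol is carried as a triisopropylsilyl ether and not as a benzyl ether. Raney nickel can cleave aryl benzyl ethers during desulfurisation, and a later hydrogenolysis would put the C9 benzylic C–O bond at risk.
- Stereochemical bookkeeping: 5R acetal, then 4R (anti addition), 3S (trans lactone) and R carbinol (anti aldol); these become 7R, 8S and 9R.

Step 1
Reactants: 1 syringaldehyde (4-hydroxy-3,5-dimethoxybenzaldehyde)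
Product: 2 4-(1,3-dithian-2-yl)-2,6-dimethoxyphenol
Conditions: HS(CH2)3SH, BF3·OEt2 (cat.), CH2Cl2, 0 °C → rt
Reagents that add atoms: propane-1,3-dithiol, SCCCS
Why: Lewis-acid-catalysed dithioacetalisation of an aromatic aldehyde is dependable and tolerates the free phenol, and it turns the formyl carbon into the acyl-anion equivalent that will become C6.

Step 2
Reactants: 2 4-(1,3-dithian-2-yl)-2,6-dimethoxyphenol
Product: 3 2-[3,5-dimethoxy-4-(triisopropylsilyloxy)phenyl]-1,3-dithiane
Conditions: TIPSCl, imidazole, DMF, rt → 40 °C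
Reagents that add atoms: triisopropylsilyl chloride, CC(C)[Si](Cl)(C(C)C)C(C)C
Why: Imidazole-promoted O-silylation of the phenol gives a bulky aryl silyl ether that should withstand n-BuLi, Raney Ni and hydride reagents and can later be removed with fluoride.

Step 3
Reactants: 4 furfural
Product: 6 5-hydroxyfuran-2(5H)-one (racemic), via furan endoperoxide 5 (not isolated)
Conditions: O2, rose bengal (cat.), hν (visible), MeOH, 20 °C
Reagents that add atoms: oxygen, O=O
Why: Dye-sensitised singlet oxygen adds across the furan in a [4+2] photooxygenation and methanolysis of the endoperoxide expels the formyl carbon as methyl formate, which leaves the γ-hydroxybutenolide.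

Step 4
Reactants: 6 5-hydroxyfuran-2(5H)-one; 7 (−)-menthol [(1R,2S,5R)-2-isopropyl-5-methylcyclohexanol]
Product: 8 (5R)-5-{[(1R,2S,5R)-2-isopropyl-5-methylcyclohexyl]oxy}furan-2(5H)-one
Conditions: CSA (cat.), toluene, reflux (Dean–Stark); crystallisation from hexane, −20 °C; mother liquor re-equilibrated with acid and recycled
Reagents that add atoms: none
Why: Acid-catalysed acetalisation of the lactol with menthol gives both C5 epimers, which interconvert through the oxocarbenium ion, and the crystalline (5R) diastereomer should be collected by crystallisation with recycling of the mother liquor, so C5 is set by the menthol auxiliary through crystallisation-driven diastereomer selection.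

Step 5
Reactants: 3 2-[3,5-dimethoxy-4-(triisopropylsilyloxy)phenyl]-1,3-dithiane; 8 (5R)-5-menthyloxyfuran-2(5H)-one; 9 3,4,5-trimethoxybenzaldehyde
Product: 12 (3S,4R,5R)-4-{2-[3,5-dimethoxy-4-(triisopropylsilyloxy)phenyl]-1,3-dithian-2-yl}-3-[(R)-hydroxy(3,4,5-trimethoxyphenyl)methyl]-5-[(1R,2S,5R)-menthyloxy]oxolan-2-one, via 2-lithio dithiane 10 (not isolated), via lithium lactone enolate 11 (not isolated)
Conditions: n-BuLi, THF, −78 → −20 °C; 8, −78 °C; 9, −78 °C; AcOH, −78 °C
Reagents that add atoms: none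
Why: n-BuLi removes the C2 proton of dithiane 3 and the soft, sulfur-stabilised benzylic anion 10 adds 1,4 to butenolide 8; the lithium lactone enolate 11 so formed attacks aldehyde 9 through a closed six-membered chair transition state (Zimmerman–Traxler type), and a cold acetic acid quench releases aldol 12. The closest known reaction type is the tandem conjugate addition–aldol (three-component Michael–aldol) coupling of 2-aryl-2-lithio-1,3-dithianes, 5-alkoxybutenolides and aromatic aldehydes used for lignan lactones. No ring is closed; the two new bonds are dithiane C2 to lactone C4 (future C6–C7) and lactone C3 to the carbinol carbon (future C8–C9). C4 is controlled by the C5 menthyloxy group, which shields its own face so that the anion enters anti and gives 4R; C3 is controlled by the new bulky C4 substituent, the aldehyde approaching the opposite enolate face to give the 3,4-trans lactone (3S). The carbinol centre is controlled by enolate geometry: the ring locks the enolate as E(O), and a chair with the aryl group equatorial gives the anti aldol, that is the R carbinol. The step needs 1,4- over 1,2-addition, secured by the soft aryl dithianyl anion and the poorly electrophilic acyl acetal carbonyl, and kinetic aldol control, secured by reaction and quench at −78 °C.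

Step 6
Reactants: 12 aldol adduct
Product: 13 (3S,4R,5R)-3-[(R)-(tert-butyldimethylsilyloxy)(3,4,5-trimethoxyphenyl)methyl]-4-{2-[3,5-dimethoxy-4-(triisopropylsilyloxy)phenyl]-1,3-dithian-2-yl}-5-[(1R,2S,5R)-menthyloxy]oxolan-2-one
Conditions: TBSOTf, 2,6-lutidine, CH2Cl2, −78 → 0 °C
Reagents that add atoms: tert-butyldimethylsilyl triflate, CC(C)(C)[Si](C)(C)OS(=O)(=O)C(F)(F)F
Why: Silyl triflate with a hindered pyridine base silylates the congested secondary benzylic alcohol without forming an alkoxide, which avoids retro-aldol cleavage and epimerisation at C3.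

Step 7
Reactants: 13 silylated dithiane lactone
Product: 14 (3S,4R,5R)-3-[(R)-(tert-butyldimethylsilyloxy)(3,4,5-trimethoxyphenyl)methyl]-4-[3,5-dimethoxy-4-(triisopropylsilyloxy)benzyl]-5-[(1R,2S,5R)-menthyloxy]oxolan-2-one
Conditions: Raney Ni (W-2, washed neutral), EtOH–THF, rt
Reagents that add atoms: none
Why: Raney nickel desulfurisation hydrogenolyses both benzylic C–S bonds of the dithioacetal to give the C6 methylene, while silyl ethers, the acyl acetal and the three stereocentres are not expected to be affected at room temperature.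

Step 8
Reactants: 14 benzyl lactone
Product: 15 (2R,3R)-2-[(R)-(tert-butyldimethylsilyloxy)(3,4,5-trimethoxyphenyl)methyl]-3-[3,5-dimethoxy-4-(triisopropylsilyloxy)benzyl]butane-1,4-diol
Conditions: LiAlH4, THF, 0 °C; then H2O, aq. NaOH
Reagents that add atoms: none
Why: Hydride reduction of the acyl acetal opens the lactone, the liberated hemiacetal expels menthoxide, and both carbonyl carbons end as primary alcohols faster than the transient aldehydes can enolise, so C7 and C8 keep their configuration.

Step 9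
Reactants: 15 diol
Product: 16 (2R,3R)-2-[(R)-(tert-butyldimethylsilyloxy)(3,4,5-trimethoxyphenyl)methyl]-3-[3,5-dimethoxy-4-(triisopropylsilyloxy)benzyl]butane-1,4-diyl dimethanesulfonate
Conditions: MsCl, Et3N, CH2Cl2, −20 → 0 °C
Reagents that add atoms: methanesulfonyl chloride, CS(=O)(=O)Cl
Why: Mesylation through sulfene with Et3N converts both primary alcohols quickly at low temperature, faster than a mono-sulfonate could cyclise to a tetrahydrofuran.

Step 10
Reactants: 16 dimesylate
Product: 17 (1R,2S,3R)-1-(tert-butyldimethylsilyloxy)-4-[3,5-dimethoxy-4-(triisopropylsilyloxy)phenyl]-2,3-dimethyl-1-(3,4,5-trimethoxyphenyl)butane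
Conditions: LiBHEt3, THF, 0 °C → rt; then H2O
Reagents that add atoms: none
Why: LiBHEt3 is a strong hydride nucleophile that displaces primary sulfonates by SN2, which turns both CH2OMs groups into the C7 and C8 methyl groups and leaves the silyl ethers alone.

Step 11
Reactants: 17 bis-silyl ether
Product: 18 4-[(2R,3S,4R)-4-(tert-butyldimethylsilyloxy)-2,3-dimethyl-4-(3,4,5-trimethoxyphenyl)butyl]-2,6-dimethoxyphenol
Conditions: Bu4NF (1.05 equiv), THF, 0 °C; then H2O
Reagents that add atoms: none
Why: Fluoride cleaves the aryl silyl ether far faster than the hindered secondary alkyl silyl ether because phenoxide is the better leaving group, so a stoichiometric charge at 0 °C should release only the ring-B phenol (chemoselective desilylation).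

Step 12
Reactants: 18 phenol
Product: 19 (7R,8S,9R)-9-(tert-butyldimethylsilyloxy)-2,3,3',4,5'-pentamethoxy-7,8-dimethyl-6,7,8,9-tetrahydrospiro[benzo[7]annulene-5,1'-cyclohexa[2,5]dien]-4'-one
Conditions: PhI(OCOCF3)2, NaHCO3 (solid), CF3CH2OH, −40 °C
Reagents that add atoms: none
Why: Oxidative dearomatisation of the para-alkylphenol by the hypervalent iodine reagent makes C5 electrophilic and the ring-A carbon ortho to the C9 side chain and para to a methoxy group attacks it (ipso-type Friedel–Crafts spirocyclisation forming the seven-membered ring), the methoxy-blocked ortho positions of the phenol and the symmetry of ring A leaving a single mode of closure that creates no stereocentre.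

Step 13
Reactants: 19 spirodienone silyl ether
Product: 20 (7R,8S,9R)-9-hydroxy-2,3,3',4,5'-pentamethoxy-7,8-dimethyl-6,7,8,9-tetrahydrospiro[benzo[7]annulene-5,1'-cyclohexa[2,5]dien]-4'-one (CNP0288561.1)
Conditions: Bu4NF, AcOH, THF, 0 °C → rt
Reagents that add atoms: none
Why: Acetic-acid-buffered fluoride removes the secondary silyl ether under near-neutral conditions (desilylation) that should spare the cross-conjugated dienone and leave C9 untouched.

Compound list
1 | syringaldehyde (4-hydroxy-3,5-dimethoxybenzaldehyde) | COc1cc(C=O)cc(OC)c1O | starting material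
2 | 4-(1,3-dithian-2-yl)-2,6-dimethoxyphenol | COc1cc(cc(OC)c1O)C1SCCCS1 | intermediate
3 | 2-[3,5-dimethoxy-4-(triisopropylsilyloxy)phenyl]-1,3-dithiane | COc1cc(cc(OC)c1O[Si](C(C)C)(C(C)C)C(C)C)C1SCCCS1 | intermediate
4 | furfural | O=Cc1ccco1 | starting material
5 | furan endoperoxide, 2,3,7-trioxabicyclo[2.2.1]hept-5-ene-1-carbaldehyde (not isolated) | O=CC12C=CC(OO1)O2 | intermediate
6 | 5-hydroxyfuran-2(5H)-one (racemic) | O=C1C=CC(O)O1 | intermediate
7 | (−)-menthol, (1R,2S,5R)-2-isopropyl-5-methylcyclohexanol | CC(C)[C@@H]1CC[C@@H](C)C[C@H]1O | starting material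
8 | (5R)-5-{[(1R,2S,5R)-2-isopropyl-5-methylcyclohexyl]oxy}furan-2(5H)-one | O=C1C=C[C@H](O[C@@H]2C[C@H](C)CC[C@H]2C(C)C)O1 | intermediate
9 | 3,4,5-trimethoxybenzaldehyde | COc1cc(C=O)cc(OC)c1OC | starting material
10 | 2-lithio-2-[3,5-dimethoxy-4-(triisopropylsilyloxy)phenyl]-1,3-dithiane (not isolated) | [Li]C1(SCCCS1)c1cc(OC)c(O[Si](C(C)C)(C(C)C)C(C)C)c(OC)c1 | intermediate
11 | lithium enolate of (4R,5R)-4-(2-aryl-1,3-dithian-2-yl)-5-menthyloxyoxolan-2-one (not isolated) | COc1cc(cc(OC)c1O[Si](C(C)C)(C(C)C)C(C)C)C1(SCCCS1)[C@@H]2C=C(O[Li])O[C@H]2O[C@@H]3C[C@H](C)CC[C@H]3C(C)C | intermediate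
12 | (3S,4R,5R)-4-{2-[3,5-dimethoxy-4-(triisopropylsilyloxy)phenyl]-1,3-dithian-2-yl}-3-[(R)-hydroxy(3,4,5-trimethoxyphenyl)methyl]-5-[(1R,2S,5R)-menthyloxy]oxolan-2-one | COc1cc(cc(OC)c1O[Si](C(C)C)(C(C)C)C(C)C)C1(SCCCS1)[C@@H]([C@H](O[C@@H]2C[C@H](C)CC[C@H]2C(C)C)OC3=O)[C@H]3[C@@H](O)c1cc(OC)c(OC)c(OC)c1 | intermediate
13 | tert-butyldimethylsilyl ether of 12 at the carbinol oxygen | COc1cc(cc(OC)c1O[Si](C(C)C)(C(C)C)C(C)C)C1(SCCCS1)[C@@H]([C@H](O[C@@H]2C[C@H](C)CC[C@H]2C(C)C)OC3=O)[C@H]3[C@@H](O[Si](C)(C)C(C)(C)C)c1cc(OC)c(OC)c(OC)c1 | intermediate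
14 | (3S,4R,5R)-3-[(R)-(tert-butyldimethylsilyloxy)(3,4,5-trimethoxyphenyl)methyl]-4-[3,5-dimethoxy-4-(triisopropylsilyloxy)benzyl]-5-[(1R,2S,5R)-menthyloxy]oxolan-2-one | COc1cc(cc(OC)c1O[Si](C(C)C)(C(C)C)C(C)C)C[C@@H]([C@H](O[C@@H]2C[C@H](C)CC[C@H]2C(C)C)OC3=O)[C@H]3[C@@H](O[Si](C)(C)C(C)(C)C)c1cc(OC)c(OC)c(OC)c1 | intermediate
15 | (2R,3R)-2-[(R)-(tert-butyldimethylsilyloxy)(3,4,5-trimethoxyphenyl)methyl]-3-[3,5-dimethoxy-4-(triisopropylsilyloxy)benzyl]butane-1,4-diol | COc1cc(cc(OC)c1O[Si](C(C)C)(C(C)C)C(C)C)C[C@@H](CO)[C@H](CO)[C@@H](O[Si](C)(C)C(C)(C)C)c1cc(OC)c(OC)c(OC)c1 | intermediate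
16 | bis(methanesulfonate) of diol 15 | COc1cc(cc(OC)c1O[Si](C(C)C)(C(C)C)C(C)C)C[C@@H](COS(C)(=O)=O)[C@H](COS(C)(=O)=O)[C@@H](O[Si](C)(C)C(C)(C)C)c1cc(OC)c(OC)c(OC)c1 | intermediate
17 | (1R,2S,3R)-1-(tert-butyldimethylsilyloxy)-4-[3,5-dimethoxy-4-(triisopropylsilyloxy)phenyl]-2,3-dimethyl-1-(3,4,5-trimethoxyphenyl)butane | COc1cc(cc(OC)c1O[Si](C(C)C)(C(C)C)C(C)C)C[C@@H](C)[C@H](C)[C@@H](O[Si](C)(C)C(C)(C)C)c1cc(OC)c(OC)c(OC)c1 | intermediate
18 | 4-[(2R,3S,4R)-4-(tert-butyldimethylsilyloxy)-2,3-dimethyl-4-(3,4,5-trimethoxyphenyl)butyl]-2,6-dimethoxyphenol | COc1cc(cc(OC)c1O)C[C@@H](C)[C@H](C)[C@@H](O[Si](C)(C)C(C)(C)C)c1cc(OC)c(OC)c(OC)c1 | intermediate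
19 | (7R,8S,9R)-9-(tert-butyldimethylsilyloxy)-2,3,3',4,5'-pentamethoxy-7,8-dimethyl-6,7,8,9-tetrahydrospiro[benzo[7]annulene-5,1'-cyclohexa[2,5]dien]-4'-one | COC1=CC2(C=C(OC)C1=O)C[C@@H](C)[C@H](C)[C@@H](O[Si](C)(C)C(C)(C)C)c1cc(OC)c(OC)c(OC)c12 | intermediate
20 | (7R,8S,9R)-9-hydroxy-2,3,3',4,5'-pentamethoxy-7,8-dimethyl-6,7,8,9-tetrahydrospiro[benzo[7]annulene-5,1'-cyclohexa[2,5]dien]-4'-one (CNP0288561.1) | COC1=CC2(C=C(OC)C1=O)C[C@@H](C)[C@H](C)[C@@H](O)c1cc(OC)c(OC)c(OC)c12 | target

Total step count: 13.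
Longest linear sequence: 11 steps (steps 1, 2 and 5 to 13, from syringaldehyde); the butenolide arm is steps 3 and 4.

Steps most likely to fail

Step 5. The aldol may lose diastereocontrol at the carbinol carbon, either because the chair transition state of the lithium enolate discriminates weakly between the two aldehyde faces or because the aldolate equilibrates by retro-aldol before the quench. The fallback sets out from crude 12 (both carbinol epimers) and comes back at 12 as one epimer. Oxidation with Dess–Martin periodinane (CH2Cl2, rt) should converge the mixture on the trans β-keto lactone (3S,4R,5R)-4-{2-[3,5-dimethoxy-4-(triisopropylsilyloxy)phenyl]-1,3-dithian-2-yl}-5-[(1R,2S,5R)-menthyloxy]-3-(3,4,5-trimethoxybenzoyl)oxolan-2-one F1. Reduction of the ketone with the non-chelating pair LiBHEt3/CeCl3 (THF, −78 °C) is expected to follow the Felkin–Anh mode, with the lactone carbonyl anti to the incoming hydride, and to return the anti alcohol 12. The carbinol centre is then set by reagent-controlled reduction and not by the aldol; the chelating reagent Zn(BH4)2 is expected to give the opposite (syn) epimer and serves as a check on the sense.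

Step 12. The dearomatised cation may be intercepted by the C9 oxygen (the silyl ether being labilised by the acid that the oxidant releases) or by the solvent instead of by ring A, and the dienone may rearrange under acid. The fallback changes the C9 protecting group to an acetate, whose oxygen is neither nucleophilic nor acid-labile; it sets out from 17 and comes back at target 20, bypassing 18 and 19.
- Excess Bu4NF (THF, rt → 40 °C) should remove both silyl groups and give 4-[(2R,3S,4R)-4-hydroxy-2,3-dimethyl-4-(3,4,5-trimethoxyphenyl)butyl]-2,6-dimethoxyphenol F2.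
- Ac2O, pyridine and DMAP should give the diacetate (1R,2S,3R)-4-(4-acetoxy-3,5-dimethoxyphenyl)-2,3-dimethyl-1-(3,4,5-trimethoxyphenyl)butyl acetate F3.
- Pyrrolidine (CH2Cl2, 0 °C) should cleave only the aryl acetate by aminolysis and give (1R,2S,3R)-4-(4-hydroxy-3,5-dimethoxyphenyl)-2,3-dimethyl-1-(3,4,5-trimethoxyphenyl)butyl acetate F4.
- PhI(OCOCF3)2 with solid NaHCO3 in CF3CH2OH at −40 °C should give the spirodienone acetate (7R,8S,9R)-2,3,3',4,5'-pentamethoxy-7,8-dimethyl-4'-oxo-6,7,8,9-tetrahydrospiro[benzo[7]annulene-5,1'-cyclohexa[2,5]dien]-9-yl acetate F5.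
- K2CO3 in MeOH at 0 °C should remove the acetate and give 20.

Step 10. Hydride may attack sulfur instead of carbon at the two β-branched primary centres and return alcohol, or on warming the C9 silyloxy oxygen may displace the 1,4-related mesylate to give a tetrahydrofuran. The fallback replaces hydride by a soft sulfur nucleophile and removes sulfur afterwards; it sets out from 16 and comes back at 17. Na2S·9H2O in DMF at 50 °C should close, by double SN2, the trans thiolane (3S,4R)-3-[(R)-(tert-butyldimethylsilyloxy)(3,4,5-trimethoxyphenyl)methyl]-4-[3,5-dimethoxy-4-(triisopropylsilyloxy)benzyl]thiolane F6. Raney Ni (EtOH–THF, rt) should then cleave both C–S bonds, turn the two ring CH2 groups into the C7 and C8 methyl groups and give 17.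

Further compounds
F1 | step 5 | (3S,4R,5R)-4-{2-[3,5-dimethoxy-4-(triisopropylsilyloxy)phenyl]-1,3-dithian-2-yl}-5-[(1R,2S,5R)-menthyloxy]-3-(3,4,5-trimethoxybenzoyl)oxolan-2-one | COc1cc(cc(OC)c1O[Si](C(C)C)(C(C)C)C(C)C)C1(SCCCS1)[C@@H]([C@H](O[C@@H]2C[C@H](C)CC[C@H]2C(C)C)OC3=O)[C@H]3C(=O)c1cc(OC)c(OC)c(OC)c1
F2 | step 12 | 4-[(2R,3S,4R)-4-hydroxy-2,3-dimethyl-4-(3,4,5-trimethoxyphenyl)butyl]-2,6-dimethoxyphenol | COc1cc(cc(OC)c1O)C[C@@H](C)[C@H](C)[C@@H](O)c1cc(OC)c(OC)c(OC)c1
F3 | step 12 | (1R,2S,3R)-4-(4-acetoxy-3,5-dimethoxyphenyl)-2,3-dimethyl-1-(3,4,5-trimethoxyphenyl)butyl acetate | COc1cc(cc(OC)c1OC(C)=O)C[C@@H](C)[C@H](C)[C@@H](OC(C)=O)c1cc(OC)c(OC)c(OC)c1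
F4 | step 12 | (1R,2S,3R)-4-(4-hydroxy-3,5-dimethoxyphenyl)-2,3-dimethyl-1-(3,4,5-trimethoxyphenyl)butyl acetate | COc1cc(cc(OC)c1O)C[C@@H](C)[C@H](C)[C@@H](OC(C)=O)c1cc(OC)c(OC)c(OC)c1
F5 | step 12 | (7R,8S,9R)-2,3,3',4,5'-pentamethoxy-7,8-dimethyl-4'-oxo-6,7,8,9-tetrahydrospiro[benzo[7]annulene-5,1'-cyclohexa[2,5]dien]-9-yl acetate | COC1=CC2(C=C(OC)C1=O)C[C@@H](C)[C@H](C)[C@@H](OC(C)=O)c1cc(OC)c(OC)c(OC)c12
F6 | step 10 | (3S,4R)-3-[(R)-(tert-butyldimethylsilyloxy)(3,4,5-trimethoxyphenyl)methyl]-4-[3,5-dimethoxy-4-(triisopropylsilyloxy)benzyl]thiolane | COc1cc(cc(OC)c1O[Si](C(C)C)(C(C)C)C(C)C)C[C@H]2CSC[C@@H]2[C@@H](O[Si](C)(C)C(C)(C)C)c1cc(OC)c(OC)c(OC)c1
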